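**Retrosynthetic overview**
1. The strategy rests on ring carbons C9(=O)–C10(Me) and C4(Me)–C5 of the ten-membered carbocycle: they map onto a cyclodeca-1(10),4-dien-9-one, the cycloreversion product of a bicyclo[2.2.0]hexane made from a 2-methylcyclohexenone (C5–C10) and a 1-methylcyclobutene (C1–C4).
2. Target ⇐ C2 ketone (chelation-controlled reduction) ⇐ C13 silyl ether (mesylate elimination to the methylene lactone) ⇐ C5 angeloylation ⇐ syn-dihydroxylation of E-C4=C5 ⇐ conjugate reduction of C1=C10 ⇐ dienone 26 ⇐ thermolysis of photoadduct 25.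
3. Key disconnection: C1–C10 and C4–C5 by [2+2] photocycloaddition of enone-lactone 24 with 3,3-dimethoxy-1-methylcyclobutene 6.
4. 24 ⇐ (R)-carvone: side-chain chlorination and hydroboration (C11–C13), Shapiro diene, Pd-catalysed 1,4-acetoxylactonisation (C6–O and C9–O), oxidation to the enone, C8 hydroxylation and Mitsunobu inversion. 6 ⇐ propyne + dichloroketene.
5. Ring order: cyclobutene (step 1), lactone on the carvone ring (step 11), central cyclobutane (step 16), ten-membered ring by cycloreversion (step 17).

Key step: step 16

**Remarks on the chemistry**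
- Numbering: carbocycle C1–C10 (C2 CHOH, C4 C(Me)OH, C5 CH–O-angelate, C6 lactone O–CH, C7, C8 CH–O-isobutyrate, C9 ketone, C10 CHMe); C11, C12, C13 = lactone α-carbon, carbonyl, methylene carbon.
- (R)-Carvone is used: the Shapiro/1,4-oxidation sequence turns the carvone carbonyl carbon into C5 and carvone C3 into C9, and with this mapping the carvone stereocentre has the configuration required at C7.
- C11 is a temporary, epimerisable centre: it is carried as the exo epimer (CH2OSi trans to C8 on the lactone ring) and is erased in step 22.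
- The cis-fused photoadduct is assumed to open to the (1(10)Z,4E)-diene; the E geometry at C4=C5 is what makes syn-dihydroxylation the correct oxygenation.
- The target is drawn as the open 2-hydroxy-9-ketone; a transannular hemiketal, if present, is a tautomer of the same compound.

**Step 1**
Reactants: 1 propyne; 2 trichloroacetyl chloride
Product: 4 4,4-dichloro-3-methylcyclobut-2-en-1-one, via dichloroketene 3 (not isolated)
Conditions: Zn(Cu), Et2O/DME, 0 °C to rt
Reagents that add atoms: none
Why: Zinc dechlorinates 2 to dichloroketene, which undergoes the thermal ketene–alkyne [2+2] cycloaddition; the unsubstituted alkyne carbon bonds to the ketene carbonyl carbon, so the methyl ends on C3 of the cyclobutenone.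

**Step 2**
Reactants: 4 4,4-dichloro-3-methylcyclobut-2-en-1-one
Product: 5 3-methylcyclobut-2-en-1-one
Conditions: Zn, AcOH, TMEDA, EtOH, 0 °C to rt
Reagents that add atoms: none
Why: Zinc-mediated reductive dehalogenation of the α,α-dichloroketone (zinc enolate protonated by AcOH) removes both chlorines and leaves the strained enone intact.

**Step 3**
Reactants: 5 3-methylcyclobut-2-en-1-one
Product: 6 3,3-dimethoxy-1-methylcyclobut-1-ene
Conditions: MeOSiMe3 (2.5 equiv), Me3SiOTf (cat.), CH2Cl2, −78 °C; pyridine quench
Reagents that add atoms: methoxytrimethylsilane, CO[Si](C)(C)C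
Why: Noyori acetalisation under aprotic conditions converts the enone carbonyl into the dimethyl ketal without conjugate addition of methanol or double-bond migration.

**Step 4**
Reactants: 7 (R)-carvone
Product: 8 (R)-5-(3-chloroprop-1-en-2-yl)-2-methylcyclohex-2-en-1-one
Conditions: Ca(OCl)2, CO2 (solid), CH2Cl2/H2O, 0 °C
Reagents that add atoms: calcium hypochlorite, [Ca+2].[O-]Cl.[O-]Cl
Why: Ene-type allylic chlorination by HOCl formed in situ takes place only at the electron-rich 1,1-disubstituted alkene; the electron-poor enone and the ring stereocentre are untouched.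

**Step 5**
Reactants: 8 (R)-5-(3-chloroprop-1-en-2-yl)-2-methylcyclohex-2-en-1-one
Product: 10 (R)-5-(3-hydroxyprop-1-en-2-yl)-2-methylcyclohex-2-en-1-one, via allylic acetate 9 (not isolated)
Conditions: KOAc, Bu4NI (cat.), DMF, 60 °C; then K2CO3, MeOH, 0 °C
Reagents that add atoms: potassium acetate, CC(=O)[O-].[K+]
Why: SN2 displacement of the primary allylic chloride by acetate followed by methanolysis of the acetate gives the allylic alcohol without exposing the enone to hydroxide.

**Step 6**
Reactants: 10 (R)-5-(3-hydroxyprop-1-en-2-yl)-2-methylcyclohex-2-en-1-one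
Product: 11 (R)-5-[3-(tert-butyldimethylsilyloxy)prop-1-en-2-yl]-2-methylcyclohex-2-en-1-one
Conditions: TBSCl, imidazole, DMF, rt
Reagents that add atoms: tert-butyldimethylsilyl chloride, CC(C)(C)[Si](C)(C)Cl
Why: Standard silylation of the primary alcohol installs the C13 oxygen mask, which is inert to organolithium, borane, light and heat.

**Step 7**
Reactants: 11 silyl ether of 10
Product: 12 (E)-4-methylbenzenesulfonylhydrazone of 11
Conditions: TsNHNH2, MeOH, rt
Reagents that add atoms: 4-methylbenzenesulfonohydrazide, Cc1ccc(cc1)S(=O)(=O)NN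
Why: Condensation of the enone carbonyl with tosylhydrazide gives the hydrazone, whose NHTs group sits syn to the α'-CH2 as the Shapiro reaction requires.

**Step 8**
Reactants: 12 tosylhydrazone
Product: 14 (R)-5-[3-(tert-butyldimethylsilyloxy)prop-1-en-2-yl]-2-methylcyclohexa-1,3-diene, via dienyllithium 13 (not isolated)
Conditions: MeLi (2.3 equiv), Et2O, 0 °C to rt; H2O
Reagents that add atoms: none
Why: Shapiro reaction of an α,β-unsaturated tosylhydrazone: syn α'-deprotonation, loss of sulfinate and N2 give the dienyllithium, protonated on quench, so the former carbonyl carbon becomes C5 of the diene C6=C5–C10(Me)=C9.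

**Step 9**
Reactants: 14 silyloxy triene
Product: 16 3-(tert-butyldimethylsilyloxy)-2-(4-methylcyclohexa-2,4-dien-1-yl)propan-1-ol (both C11 epimers), via B-alkyl-9-BBN adduct 15 (not isolated)
Conditions: 9-BBN (1.05 equiv), THF, 0 °C to rt; then NaOH, H2O2, 0 °C
Reagents that add atoms: hydrogen peroxide, OO
Why: Brown hydroboration–oxidation: 9-BBN adds anti-Markovnikov to the terminal 1,1-disubstituted alkene much faster than to the endocyclic conjugated diene; C11 forms as an epimer mixture that is corrected in step 12 and erased in step 22.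

**Step 10**
Reactants: 16 diene alcohol
Product: 17 3-(tert-butyldimethylsilyloxy)-2-(4-methylcyclohexa-2,4-dien-1-yl)propanoic acid (both C11 epimers)
Conditions: TEMPO (0.2 equiv), PhI(OAc)2 (2.2 equiv), MeCN/H2O, rt
Reagents that add atoms: water, O
Why: Oxoammonium-mediated oxidation of the primary alcohol to the aldehyde and of its hydrate to the acid proceeds without strong acid or base and tolerates the diene and the silyl ether.

**Step 11**
Reactants: 17 diene acid
Product: 18 cis-fused acetoxy lactone (5-acetoxy-6-methyl-3-[(tert-butyldimethylsilyloxy)methyl]-3a,4,5,7a-tetrahydro-1-benzofuran-2(3H)-one; C6–O cis to C7–C11; C9 acetate trans to the lactone oxygen; both C11 epimers)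
Conditions: Pd(OAc)2 (5 mol%), p-benzoquinone (20 mol%), MnO2 (1.5 equiv), AcOH/acetone 1:4, rt
Reagents that add atoms: acetic acid, CC(=O)O
Why: Palladium-catalysed 1,4-oxidation of the conjugated diene (1,4-acetoxylactonisation): divalent palladium binds the diene face anti to the side chain, the carboxylate attacks C6 anti to the metal and so closes the cis-fused γ-lactone, and acetate is transferred from palladium to C9 of the π-allyl unit; quinone/MnO2 reoxidise zerovalent palladium.

**Step 12**
Reactants: 18 acetoxy lactone
Product: 19 allylic alcohol lactone (C9–OH; C11 exo)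
Conditions: NaOMe (0.3 equiv), MeOH, 0 °C to rt; AcOH quench
Reagents that add atoms: none
Why: Transesterification removes the allylic acetate, and under the same methoxide conditions the lactone α-carbon C11 should equilibrate by enolisation to the exo epimer, in which the silyloxymethyl group is trans to C8.

**Step 13**
Reactants: 19 allylic alcohol lactone
Product: 20 enone-lactone unsubstituted at C8 (6-methyl-3-[(tert-butyldimethylsilyloxy)methyl]-3a,4-dihydro-1-benzofuran-2,5(3H,7aH)-dione)
Conditions: Dess–Martin periodinane, NaHCO3, CH2Cl2, 0 °C to rt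
Reagents that add atoms: none
Why: Dess–Martin oxidation of the secondary allylic alcohol gives the C9 enone and erases the C9 stereocentre, so the diastereoselectivity of acetate delivery in step 11 is of no consequence.

**Step 14**
Reactants: 20 enone-lactone
Product: 22 8-hydroxy enone-lactone (C8–OH trans to the C7–C11 bond), via sodium dienolate 21 (not isolated)
Conditions: NaN(SiMe3)2 (1.1 equiv), THF, −78 °C; then 2-(phenylsulfonyl)-3-phenyloxaziridine; NH4Cl (aq)
Reagents that add atoms: 2-(phenylsulfonyl)-3-phenyloxaziridine, O=S(=O)(N1OC1c1ccccc1)c1ccccc1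
Why: Kinetic deprotonation at the only ketone α-CH2 (C8) gives the cross-conjugated dienolate, and the Davis oxaziridine transfers oxygen to the convex face, anti to the adjacent C7–C11 bond, which sets C8–OH trans to the lactone.

**Step 15**
Reactants: 22 8-hydroxy enone-lactone; 23 isobutyric acid
Product: 24 enone-lactone precursor (C6–O, C7–C11 and C8–O-isobutyrate all cis; C13 as silyl ether)
Conditions: PPh3, DIAD, THF, 0 °C to rt
Reagents that add atoms: none
Why: Mitsunobu esterification displaces the activated α-keto carbinol oxygen by isobutyrate in an SN2 process that is accelerated by the adjacent carbonyl, inverting C8 to the configuration of the target.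

**Step 16**
Reactants: 24 enone-lactone precursor; 6 3,3-dimethoxy-1-methylcyclobut-1-ene
Product: 25 cis-anti-cis photoadduct (cyclohexanone fused to the lactone and to a bicyclo[2.2.0]hexane; new bonds C1–C10 and C4–C5)
Conditions: hν (350 nm, Pyrex), 6 (5 equiv), degassed PhMe, −20 °C
Reagents that add atoms: none
Why: Excitation of the enone at 350 nm and intersystem crossing give the triplet enone, which adds to the ground-state cyclobutene through a triplet 1,4-diradical that closes after spin inversion; the closest known reaction type is the intermolecular [2+2] photocycloaddition of cyclohexenones with cyclobutenes. The one ring that closes, the central cyclobutane C10–C5–C4–C1, is formed intermolecularly by two successive radical bond formations (C5–C4 and C10–C1), so no tether and no exo or endo mode is involved. C5 and C10 are set by the enone face: the lactone (C6–O, C7–C11) and the C8 isobutyrate all lie on one face of the cyclohexenone, so the cyclobutene adds to the opposite face and the four-membered ring is cis-fused to the six-membered ring. C1 and C4 are cis by the constraint of the cyclobutene ring and take the anti orientation that keeps C2 and C3 away from the cyclohexanone. The selectivity the route needs is the head-to-tail regiochemistry (C4 to C5, C1 to C10); it is secured because this orientation joins each methyl-bearing carbon to a CH carbon, whereas the head-to-head mode would join the quaternary centres C10 and C4, and because the more substituted alkene carbon of an alkyl-substituted alkene normally bonds to the enone β-carbon. Facial and syn/anti selectivity need not be complete, since all four cyclobutane stereocentres are destroyed in step 17.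

**Step 17**
Reactants: 25 photoadduct
Product: 26 (1(10)Z,4E)-2,2-dimethoxycyclodeca-1(10),4-dien-9-one lactone
Conditions: PhMe (0.01 M), BHT (cat.), base-washed sealed tube, 165 °C
Reagents that add atoms: none
Why: Thermal cycloreversion of the bicyclo[2.2.0]hexane: homolysis of the strained central C1–C4 bond gives a cyclohexane-1,4-diyl that fragments across C5–C10 (the more substituted bond, next to the C9 carbonyl), so the two bonds made in step 16 remain as ring bonds of the ten-membered ring; in the chair-like diyl C6 should be equatorial and the smaller C9 carbonyl carbon axial, which corresponds to the 4E alkene and the 1(10)Z enone.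

**Step 18**
Reactants: 26 cyclodecadienone
Product: 27 (4E)-2,2-dimethoxy-10-methylcyclodec-4-en-9-one lactone (C10 as in the target)
Conditions: [(Ph3P)CuH]6 (0.4 equiv), degassed PhH, H2O (5 equiv), rt
Reagents that add atoms: none
Why: Stryker conjugate reduction delivers hydride only to C1 of the enone (the isolated alkene, esters and ketal are inert), and the copper enolate is protonated at C10 from the outer face of the ring, anti to C7 with the C8–O bond held anti to the enolate C–O bond, which should place the 10-methyl anti to the 8-acyloxy group; the centre is α to the ketone and so remains epimerisable.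

**Step 19**
Reactants: 27 cyclodecenone
Product: 28 4,5-diol (4-OH tertiary, 5-OH secondary, configurations as in the target)
Conditions: OsO4 (5 mol%), NMO (1.5 equiv), acetone/H2O 5:1, 0 °C to rt
Reagents that add atoms: osmium tetroxide, O=[Os](=O)(=O)=O; N-methylmorpholine N-oxide, C[N+]1([O-])CCOCC1; water, O
Why: Upjohn syn-dihydroxylation: the E-alkene of the ten-membered ring can be attacked only on its outer face, and allylic 1,3-strain between the 4-methyl and C6 keeps H6 in the alkene plane, so the open face is the one syn to the lactone oxygen and suprafacial addition should give both new centres as required.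

**Step 20**
Reactants: 28 4,5-diol; 29 angelic acid
Product: 31 5-O-angelate, via angeloyl 2,4,6-trichlorobenzoyl anhydride 30 (not isolated)
Conditions: 29, 2,4,6-trichlorobenzoyl chloride, Et3N, PhMe, rt; then 28, 75 °C
Reagents that add atoms: none
Why: Yamaguchi-type mixed-anhydride esterification acylates the secondary C5 hydroxyl only (the tertiary C4 hydroxyl is inert), and omitting a nucleophilic amine catalyst avoids Z-to-E isomerisation of the angelate to the tiglate.

**Step 21**
Reactants: 31 5-O-angelate
Product: 32 primary alcohol at C13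
Conditions: Bu4NF, AcOH (1:1), THF, 0 °C to rt
Reagents that add atoms: none
Why: Fluoride-mediated desilylation buffered with acetic acid frees the primary alcohol without base-induced epimerisation at C8 or C10 and without touching the ketal.

**Step 22**
Reactants: 32 primary alcohol
Product: 34 α-methylene lactone with the C2 ketal, via primary mesylate 33 (not isolated)
Conditions: MsCl, Et3N, CH2Cl2, 0 °C; then DBU, 0 °C
Reagents that add atoms: none
Why: Only the primary hydroxyl is sulfonylated (the tertiary C4 hydroxyl does not react), and E1cB elimination through the lactone enolate gives the exocyclic methylene and erases C11.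

**Step 23**
Reactants: 34 methylene lactone ketal
Product: 35 2-ketone (β-hydroxy ketone with the C4 hydroxyl)
Conditions: PPTS (0.2 equiv), acetone/H2O 10:1, rt
Reagents that add atoms: water, O
Why: Mild acid hydrolysis cleaves the dimethyl ketal of the medium-ring ketone while the tertiary β-hydroxyl, the esters and the methylene lactone survive.

**Step 24**
Reactants: 35 2-ketone
Product: 36 target CNP0184688.2
Conditions: catecholborane (3 equiv), THF, −10 °C; then KNaC4H4O6 (aq)
Reagents that add atoms: none
Why: Catecholborane syn-reduction of a β-hydroxy ketone: the boryl ether of the C4 hydroxyl chelates the C2 carbonyl, the rest of the ten-membered ring bridges one face of this chelate, and a second equivalent delivers hydride to the open outer face to give the 2,4-cis diol; the hindered C9 ketone and the unsaturated esters do not react.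

**Compound list**
1 | propyne | CC#C | starting material
2 | trichloroacetyl chloride | ClC(Cl)(Cl)C(Cl)=O | starting material
3 | dichloroketene | ClC(Cl)=C=O | intermediate (not isolated)
4 | 4,4-dichloro-3-methylcyclobut-2-en-1-one | CC1=CC(=O)C1(Cl)Cl | intermediate
5 | 3-methylcyclobut-2-en-1-one | CC1=CC(=O)C1 | intermediate
6 | 3,3-dimethoxy-1-methylcyclobut-1-ene | CC1=CC(OC)(OC)C1 | intermediate
7 | (R)-carvone | CC1=CC[C@H](CC1=O)C(C)=C | starting material
8 | (R)-5-(3-chloroprop-1-en-2-yl)-2-methylcyclohex-2-en-1-one | CC1=CC[C@H](CC1=O)C(=C)CCl | intermediate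
9 | (R)-5-(3-acetoxyprop-1-en-2-yl)-2-methylcyclohex-2-en-1-one | CC1=CC[C@H](CC1=O)C(=C)COC(C)=O | intermediate (not isolated)
10 | (R)-5-(3-hydroxyprop-1-en-2-yl)-2-methylcyclohex-2-en-1-one | CC1=CC[C@H](CC1=O)C(=C)CO | intermediate
11 | (R)-5-[3-(tert-butyldimethylsilyloxy)prop-1-en-2-yl]-2-methylcyclohex-2-en-1-one | CC1=CC[C@H](CC1=O)C(=C)CO[Si](C)(C)C(C)(C)C | intermediate
12 | (E)-tosylhydrazone of 11 | Cc1ccc(cc1)S(=O)(=O)N/N=C2\C[C@H](C(=C)CO[Si](C)(C)C(C)(C)C)CC=C2C | intermediate
13 | dienyllithium from 12 | CC1=CC[C@H](C=C1[Li])C(=C)CO[Si](C)(C)C(C)(C)C | intermediate (not isolated)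
14 | (R)-5-[3-(tert-butyldimethylsilyloxy)prop-1-en-2-yl]-2-methylcyclohexa-1,3-diene | CC1=CC[C@H](C=C1)C(=C)CO[Si](C)(C)C(C)(C)C | intermediate
15 | B-alkyl-9-borabicyclo[3.3.1]nonane adduct of 14 (C11 epimers) | CC1=CC[C@H](C=C1)C(CO[Si](C)(C)C(C)(C)C)CB2C3CCCC2CCC3 | intermediate (not isolated)
16 | 3-(tert-butyldimethylsilyloxy)-2-(4-methylcyclohexa-2,4-dien-1-yl)propan-1-ol (C11 epimers) | CC1=CC[C@H](C=C1)C(CO)CO[Si](C)(C)C(C)(C)C | intermediate
17 | 3-(tert-butyldimethylsilyloxy)-2-(4-methylcyclohexa-2,4-dien-1-yl)propanoic acid (C11 epimers) | CC1=CC[C@H](C=C1)C(CO[Si](C)(C)C(C)(C)C)C(=O)O | intermediate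
18 | cis-fused acetoxy lactone (C9 acetate trans to lactone oxygen; C11 epimers) | CC1=C[C@@H]2OC(=O)C(CO[Si](C)(C)C(C)(C)C)[C@@H]2C[C@H]1OC(C)=O | intermediate
19 | cis-fused allylic alcohol lactone (C11 exo) | CC1=C[C@@H]2OC(=O)[C@@H](CO[Si](C)(C)C(C)(C)C)[C@@H]2C[C@H]1O | intermediate
20 | enone-lactone unsubstituted at C8 | CC1=C[C@@H]2OC(=O)[C@@H](CO[Si](C)(C)C(C)(C)C)[C@@H]2CC1=O | intermediate
21 | sodium cross-conjugated dienolate of 20 | CC1=C[C@@H]2OC(=O)[C@@H](CO[Si](C)(C)C(C)(C)C)[C@@H]2C=C1[O-].[Na+] | intermediate (not isolated)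
22 | 8-hydroxy enone-lactone (OH trans to C7–C11) | CC1=C[C@@H]2OC(=O)[C@@H](CO[Si](C)(C)C(C)(C)C)[C@@H]2[C@@H](O)C1=O | intermediate
23 | isobutyric acid | CC(C)C(=O)O | starting material
24 | enone-lactone precursor (8-O-isobutyrate cis to the lactone) | CC1=C[C@@H]2OC(=O)[C@@H](CO[Si](C)(C)C(C)(C)C)[C@@H]2[C@H](OC(=O)C(C)C)C1=O | intermediate
25 | cis-anti-cis photoadduct | C[C@@]12C(=O)[C@@H](OC(=O)C(C)C)[C@H]3[C@H](CO[Si](C)(C)C(C)(C)C)C(=O)O[C@H]3[C@@H]1[C@@]4(C)CC(OC)(OC)[C@@H]24 | intermediate
26 | (1(10)Z,4E)-2,2-dimethoxycyclodeca-1(10),4-dien-9-one lactone | C/C1=C/C(OC)(OC)C/C(C)=C/[C@@H]2OC(=O)[C@@H](CO[Si](C)(C)C(C)(C)C)[C@@H]2[C@H](OC(=O)C(C)C)C1=O | intermediate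
27 | (4E)-2,2-dimethoxy-10-methylcyclodec-4-en-9-one lactone | C[C@H]1CC(OC)(OC)C/C(C)=C/[C@@H]2OC(=O)[C@@H](CO[Si](C)(C)C(C)(C)C)[C@@H]2[C@H](OC(=O)C(C)C)C1=O | intermediate
28 | 4,5-diol | C[C@H]1CC(OC)(OC)C[C@](C)(O)[C@@H](O)[C@@H]2OC(=O)[C@@H](CO[Si](C)(C)C(C)(C)C)[C@@H]2[C@H](OC(=O)C(C)C)C1=O | intermediate
29 | angelic acid | C/C=C(/C)C(=O)O | starting material
30 | angeloyl 2,4,6-trichlorobenzoyl anhydride | C/C=C(/C)C(=O)OC(=O)c1c(Cl)cc(Cl)cc1Cl | intermediate (not isolated)
31 | 5-O-angelate (C13 silyl ether, C2 ketal) | C[C@H]1CC(OC)(OC)C[C@](C)(O)[C@@H](OC(=O)/C(C)=C\C)[C@@H]2OC(=O)[C@@H](CO[Si](C)(C)C(C)(C)C)[C@@H]2[C@H](OC(=O)C(C)C)C1=O | intermediate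
32 | C13 primary alcohol | C[C@H]1CC(OC)(OC)C[C@](C)(O)[C@@H](OC(=O)/C(C)=C\C)[C@@H]2OC(=O)[C@@H](CO)[C@@H]2[C@H](OC(=O)C(C)C)C1=O | intermediate
33 | C13 mesylate | C[C@H]1CC(OC)(OC)C[C@](C)(O)[C@@H](OC(=O)/C(C)=C\C)[C@@H]2OC(=O)[C@@H](COS(C)(=O)=O)[C@@H]2[C@H](OC(=O)C(C)C)C1=O | intermediate (not isolated)
34 | α-methylene lactone with C2 dimethyl ketal | C[C@H]1CC(OC)(OC)C[C@](C)(O)[C@@H](OC(=O)/C(C)=C\C)[C@@H]2OC(=O)C(=C)[C@@H]2[C@H](OC(=O)C(C)C)C1=O | intermediate
35 | 2-ketone | C[C@H]1CC(=O)C[C@](C)(O)[C@@H](OC(=O)/C(C)=C\C)[C@@H]2OC(=O)C(=C)[C@@H]2[C@H](OC(=O)C(C)C)C1=O | intermediate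
36 | CNP0184688.2 | C=C1C(=O)O[C@@H]2[C@H]1[C@H](OC(=O)C(C)C)C(=O)[C@@H](C)C[C@H](O)C[C@](C)(O)[C@H]2OC(=O)/C(C)=C\C | target

**Step count**
Total: 24 steps. Longest linear sequence: 21 steps (steps 4–24 from (R)-carvone); the cyclobutene branch is 3 steps (steps 1–3).

**Steps most likely to fail**

Step 16. The excited α'-acyloxy enone may be lost to α-cleavage or acyl loss faster than the hindered, α-methylated enone is trapped by the cyclobutene, and the head-to-head orientation may compete. Fallback: the cycloaddition is moved one stage earlier. Enone-lactone 20, an ordinary 2-methylcyclohexenone chromophore, is irradiated with 6 under the same conditions to give the des-acyloxy photoadduct F1. Its ketone can enolise only toward C8 because C10 is quaternary, so NaN(SiMe3)2 and the Davis oxaziridine give the 8-hydroxy photoadduct F2 (oxygen anti to the C7–C11 bond). Mitsunobu esterification of F2 with 23 (PPh3, DIAD) then comes back to the route at 25.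

Step 17. The 1,4-diyl may fragment across C2–C3 instead of C5–C10 (giving a ketene acetal on an intact cyclohexanone), or the 1,5-diene 26 may undergo Cope rearrangement at the temperature of its formation. Fallback: the ketal of 25 is hydrolysed first (aqueous oxalic acid on SiO2, CH2Cl2) to the cyclobutanone F3. Its thermolysis (PhMe, about 130 °C) is eased by the α-keto radical at C1 and cannot take the C2–C3 path without forming a ketene, and the product, the ene-dione F4, cannot relax by Cope rearrangement for the same reason. Zn in AcOH at rt reduces the ene-dione chemoselectively to the 2,9-diketone F5, with C10 set on ketonisation. Noyori acetalisation (MeOSiMe3, Me3SiOTf) then ketalises only the unhindered C2 carbonyl, flanked by two CH2 groups, and comes back to the route at 27.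

Step 18. Protonation of the enolate at C10 has no strong control element and may show poor facial selectivity; 1,2-reduction of the hindered enone may also compete. Fallback: the order is changed and the hydrogen is delivered under catalyst control. From 26 the strained E-alkene is dihydroxylated first (OsO4, NMO; the electron-poor Z-enone reacts more slowly) to give the enone diol F6. Its C1=C10 bond is then hydrogenated with H2 and a chiral cationic iridium phosphine–oxazoline complex, [Ir(cod)(PHOX)][B(3,5-(CF3)2C6H3)4], with the ligand enantiomer chosen to add H2 to the face that gives the required C10 configuration. This comes back to the route at 28.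

**Further compounds**
F1 | step 16 | des-acyloxy photoadduct (from 20 and 6) | C[C@@]12C(=O)C[C@H]3[C@H](CO[Si](C)(C)C(C)(C)C)C(=O)O[C@H]3[C@@H]1[C@@]4(C)CC(OC)(OC)[C@@H]24
F2 | step 16 | 8-hydroxy photoadduct (OH trans to C7–C11) | C[C@@]12C(=O)[C@H](O)[C@H]3[C@H](CO[Si](C)(C)C(C)(C)C)C(=O)O[C@H]3[C@@H]1[C@@]4(C)CC(OC)(OC)[C@@H]24
F3 | step 17 | cyclobutanone from hydrolysis of 25 | C[C@@]12C(=O)[C@@H](OC(=O)C(C)C)[C@H]3[C@H](CO[Si](C)(C)C(C)(C)C)C(=O)O[C@H]3[C@@H]1[C@@]4(C)CC(=O)[C@@H]24
F4 | step 17 | (1(10)Z,4E)-cyclodeca-1(10),4-diene-2,9-dione lactone | C/C1=C/C(=O)C/C(C)=C/[C@@H]2OC(=O)[C@@H](CO[Si](C)(C)C(C)(C)C)[C@@H]2[C@H](OC(=O)C(C)C)C1=O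
F5 | step 17 | (4E)-10-methylcyclodec-4-ene-2,9-dione lactone | C[C@H]1CC(=O)C/C(C)=C/[C@@H]2OC(=O)[C@@H](CO[Si](C)(C)C(C)(C)C)[C@@H]2[C@H](OC(=O)C(C)C)C1=O
F6 | step 18 | (1(10)Z)-enone 4,5-diol | C/C1=C/C(OC)(OC)C[C@](C)(O)[C@@H](O)[C@@H]2OC(=O)[C@@H](CO[Si](C)(C)C(C)(C)C)[C@@H]2[C@H](OC(=O)C(C)C)C1=O
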